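**Plan**
- Ring numbering: O1, C2 (CH3), C3 (CHO), C4 (CH2CO2R arm), C5 (CO2Me), C6 (enol-ether CH). C5 is the α-carbon of the β-alkoxyacrylate O1–C6=C5–CO2Me and C4 lies β to the side-chain ester carbonyl. The C4–C5 ring bond is therefore cut first, to a C5 vinyl radical and a C3-tethered (E)-enoate.
- Further cuts: O1–C6 (oxa-Michael addition of the C2 alcohol to methyl propiolate), the enoate C=C (Wittig reaction with a hydroxytyrosyl phosphorane), and C3–CH2O (alkylation of methyl (S)-3-hydroxybutanoate).
- Forward: alkylation, reduction to the diol, one-flask oxidation/Wittig to attach the complete hydroxytyrosyl ester, propiolate addition, α-iodination, 6-exo radical closure of the only ring, then PMB removal, oxidation and desilylation.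
- Stereochemistry: C2 comes from the chiral pool, C3 from the anti-selective Frater–Seebach alkylation, and C4 from the chair-like transition state of the ring closure.

Key step: step 11

Abbreviations: PMB = 4-methoxybenzyl, TBS = tert-butyldimethylsilyl, TES = triethylsilyl, NIS = N-iodosuccinimide, DDQ = 2,3-dichloro-5,6-dicyano-1,4-benzoquinone, TEMPO = 2,2,6,6-tetramethylpiperidin-1-oxyl.
Remark: the radicals of step 11 are chain carriers, not compounds, and are described in words only. Iodide 20 is drawn as the (Z)-isomer expected from the elimination; either geometry would serve because the derived vinyl radical inverts rapidly.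

Step 1
Reactants: 1 4-methoxybenzyl alcohol; 2 chloromethyl methyl sulfide
Product: 4 4-methoxybenzyl (methylsulfanyl)methyl ether, via sodium 4-methoxybenzyl oxide 3 (not isolated)
Conditions: NaH, NaI (cat.), DME, 0 °C to rt
Reagents that add atoms: none
Why: Williamson etherification in which the sodium alkoxide displaces halide from the α-chloro sulfide under iodide catalysis, the standard preparation of methylthiomethyl ethers.

Step 2
Reactants: 4 4-methoxybenzyl (methylsulfanyl)methyl ether
Product: 5 4-methoxybenzyl chloromethyl ether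
Conditions: SO2Cl2, CH2Cl2, −78 °C; volatiles removed in vacuo, used crude at once
Reagents that add atoms: sulfuryl chloride O=S(=O)(Cl)Cl
Why: S-chlorination and collapse of the chlorosulfonium ion to the oxocarbenium/chloride pair is the established conversion of O,S-acetals into chloromethyl ethers, and the labile chloride is not purified.

Step 3
Reactants: 6 methyl (S)-3-hydroxybutanoate; 5 4-methoxybenzyl chloromethyl ether
Product: 8 methyl (2S,3S)-3-hydroxy-2-{[(4-methoxybenzyl)oxy]methyl}butanoate, via dilithium alkoxide enolate 7 (not isolated)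
Conditions: LiN(iPr)2 (2.1 equiv), THF, −78 to −20 °C; then 5, −78 to −20 °C; aq NH4Cl
Reagents that add atoms: none
Why: Frater–Seebach alkylation, in which the chelated dilithium alkoxide enolate is attacked by the reactive alkoxymethyl chloride on the face opposite the carbinol methyl group, so the new centre (the future C3) should form anti to the hydroxyl.

Step 4
Reactants: 8 methyl (2S,3S)-3-hydroxy-2-{[(4-methoxybenzyl)oxy]methyl}butanoate
Product: 9 (2S,3S)-2-{[(4-methoxybenzyl)oxy]methyl}butane-1,3-diol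
Conditions: LiAlH4, THF, 0 °C; H2O/NaOH work-up
Reagents that add atoms: none
Why: Hydride reduction of the ester to the primary alcohol, which leaves the PMB ether and both stereocentres untouched.

Step 5
Reactants: 10 hydroxytyrosol
Product: 11 tert-butyl{2-[3,4-bis(TBSO)phenyl]ethoxy}dimethylsilane (tris-TBS ether of hydroxytyrosol)
Conditions: TBSCl (3.3 equiv), imidazole, DMF, rt
Reagents that add atoms: tert-butyldimethylsilyl chloride CC(C)(C)[Si](C)(C)Cl
Why: Exhaustive silylation of the two phenols and the primary alcohol under imidazole catalysis (Corey silylation).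

Step 6
Reactants: 11 tris-TBS ether of hydroxytyrosol
Product: 12 2-[3,4-bis(TBSO)phenyl]ethanol
Conditions: camphorsulfonic acid (cat.), MeOH/CH2Cl2, 0 °C
Reagents that add atoms: none
Why: Acid-catalysed methanolysis cleaves the primary alkyl silyl ether far faster than the aryl silyl ethers, whose oxygen atoms are poorly basic (chemoselective desilylation).

Step 7
Reactants: 12 2-[3,4-bis(TBSO)phenyl]ethanol; 13 (triphenylphosphoranylidene)ketene
Product: 14 2-[3,4-bis(TBSO)phenyl]ethyl (triphenylphosphoranylidene)acetate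
Conditions: toluene, 80 °C; used after evaporation
Reagents that add atoms: none
Why: Addition of the alcohol across the C=C=O unit of the cumulated (Bestmann) ylide gives the ester-stabilised phosphorane directly, without halide or base that could touch the aryl silyl ethers.

Step 8
Reactants: 9 (2S,3S)-2-{[(4-methoxybenzyl)oxy]methyl}butane-1,3-diol; 14 2-[3,4-bis(TBSO)phenyl]ethyl (triphenylphosphoranylidene)acetate
Product: 16 2-[3,4-bis(TBSO)phenyl]ethyl (2E,4S,5S)-5-hydroxy-4-{[(4-methoxybenzyl)oxy]methyl}hex-2-enoate, via β-hydroxy aldehyde 15 (not isolated)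
Conditions: TEMPO (cat.), PhI(OAc)2, CH2Cl2, rt; then 14, rt
Reagents that add atoms: none
Why: Oxoammonium (TEMPO/PhI(OAc)2) oxidation selects the primary hydroxyl of the 1,3-diol, and the sensitive β-hydroxy aldehyde is trapped in the same flask by the stabilised ylide in an (E)-selective Wittig olefination, so it never meets strong base.

Step 9
Reactants: 16 2-[3,4-bis(TBSO)phenyl]ethyl (2E,4S,5S)-5-hydroxy-4-{[(4-methoxybenzyl)oxy]methyl}hex-2-enoate; 17 methyl propiolate
Product: 18 2-[3,4-bis(TBSO)phenyl]ethyl (2E,4S,5S)-5-{[(1E)-3-methoxy-3-oxoprop-1-en-1-yl]oxy}-4-{[(4-methoxybenzyl)oxy]methyl}hex-2-enoate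
Conditions: N-methylmorpholine, CH2Cl2, rt
Reagents that add atoms: none
Why: Amine-catalysed oxa-Michael addition of the only free hydroxyl to the propiolate (through the ammonium allenolate) forms the O1–C6 bond and should give the (E)-β-alkoxyacrylate.

Step 10
Reactants: 18 the (E)-β-alkoxyacrylate
Product: 20 2-[3,4-bis(TBSO)phenyl]ethyl (2E,4S,5S)-5-{[(1Z)-2-iodo-3-methoxy-3-oxoprop-1-en-1-yl]oxy}-4-{[(4-methoxybenzyl)oxy]methyl}hex-2-enoate, via iodo acetoxy adduct 19 (not isolated)
Conditions: NIS, AcOH, CH2Cl2, 0 °C to rt; then Et3N, rt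
Reagents that add atoms: N-iodosuccinimide O=C1CCC(=O)N1I; acetic acid CC(=O)O (its acetate is carried only in 19 and leaves again)
Why: Iodoacetoxylation followed by E1cB elimination, the known α-iodination of 3-alkoxyacrylates: the enol-ether α-carbon takes iodine from NIS, acetate caps the oxocarbenium ion, and Et3N expels acetic acid to restore the double bond with iodine on C5, while the electron-poor enoate stays inert.

Step 11
Reactants: 20 the (Z)-α-iodo-β-alkoxyacrylate tethered to the hydroxytyrosyl enoate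
Product: 21 methyl (2S,3S,4R)-4-(2-{2-[3,4-bis(TBSO)phenyl]ethoxy}-2-oxoethyl)-3-{[(4-methoxybenzyl)oxy]methyl}-2-methyl-3,4-dihydro-2H-pyran-5-carboxylate
Conditions: (Me3Si)3SiH (slow addition), Et3B, air, toluene (0.01 M), 0 °C to rt
Reagents that add atoms: none
Why: Ethyl radicals from Et3B/O2 start a chain in which (Me3Si)3Si• abstracts iodine from 20 to give the C5 α-ester vinyl radical; this adds to C4, the β-carbon of the tethered (E)-enoate, and the resulting ester-stabilised radical takes hydrogen from the silane to carry the chain. The closest known reaction type is the tin- or silane-mediated vinyl (and aryl) radical conjugate cyclisation onto α,β-unsaturated esters. The dihydropyran closes in the 6-exo-trig mode, forming only the C4–C5 bond and leaving the C5=C6 enol ether and the complete side-chain ester in place. The new C4 stereocentre is controlled by the existing C2 and C3 centres through a chair-like transition state in which the C2 methyl, the C3 CH2OPMB group and the enoate are all pseudo-equatorial, so the acetate arm should form trans to C3 and cis to the C2 methyl (4R). The step needs ring closure to outrun direct reduction of the vinyl radical and a 1,5-hydrogen shift from C3–H, which the slow hydrogen donor (Me3Si)3SiH, high dilution with slow silane addition and the activated enoate acceptor are meant to secure. 7-endo attack at the enoate α-carbon is disfavoured by orbital overlap and by the polarisation of the acceptor.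

Step 12
Reactants: 21 the cyclised PMB ether
Product: 22 methyl (2S,3S,4R)-4-(2-{2-[3,4-bis(TBSO)phenyl]ethoxy}-2-oxoethyl)-3-(hydroxymethyl)-2-methyl-3,4-dihydro-2H-pyran-5-carboxylate
Conditions: DDQ, CH2Cl2/pH 7 phosphate buffer, 0 °C; short filtration, used at once
Reagents that add atoms: none
Why: Oxidative PMB cleavage by DDQ (benzylic hydride abstraction, then hydrolysis of the oxocarbenium ion) spares the silyl ethers, the esters and the push-pull enol ether, and the δ-hydroxy ester is carried on immediately to forestall lactonisation.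

Step 13
Reactants: 22 the primary alcohol
Product: 23 methyl (2S,3R,4R)-4-(2-{2-[3,4-bis(TBSO)phenyl]ethoxy}-2-oxoethyl)-3-formyl-2-methyl-3,4-dihydro-2H-pyran-5-carboxylate
Conditions: Dess–Martin periodinane, pyridine, CH2Cl2, 0 °C to rt
Reagents that add atoms: none
Why: Dess–Martin oxidation under buffered, non-enolising conditions should give the aldehyde without β-elimination of the ring oxygen, and the formyl group already sits trans to both neighbours, so C3 has no drive to epimerise.

Step 14
Reactants: 23 the bis-TBS aldehyde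
Product: 24 methyl (2S,3R,4R)-4-{2-[2-(3,4-dihydroxyphenyl)ethoxy]-2-oxoethyl}-3-formyl-2-methyl-3,4-dihydro-2H-pyran-5-carboxylate (target)
Conditions: HF·pyridine, pyridine, THF, 0 °C to rt, argon
Reagents that add atoms: none
Why: Fluoride-driven cleavage of the two aryl silyl ethers (Si–F bond formation) under buffered, weakly acidic conditions leaves the aldehyde, both esters and the base-sensitive β-alkoxy aldehyde unit intact, and argon protects the free catechol.

**Compound list**
1 | 4-methoxybenzyl alcohol | COc1ccc(CO)cc1 | starting material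
2 | chloromethyl methyl sulfide | CSCCl | starting material
3 | sodium 4-methoxybenzyl oxide | COc1ccc(C[O-])cc1.[Na+] | intermediate (not isolated)
4 | 4-methoxybenzyl (methylsulfanyl)methyl ether | COc1ccc(COCSC)cc1 | intermediate
5 | 4-methoxybenzyl chloromethyl ether | COc1ccc(COCCl)cc1 | intermediate
6 | methyl (S)-3-hydroxybutanoate | C[C@H](O)CC(=O)OC | starting material
7 | dilithium alkoxide enolate of 6 (chelated) | C[C@H]([O-])/C=C(\[O-])OC.[Li+].[Li+] | intermediate (not isolated)
8 | methyl (2S,3S)-3-hydroxy-2-{[(4-methoxybenzyl)oxy]methyl}butanoate | C[C@H](O)[C@H](COCc1ccc(OC)cc1)C(=O)OC | intermediate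
9 | (2S,3S)-2-{[(4-methoxybenzyl)oxy]methyl}butane-1,3-diol | C[C@H](O)[C@H](COCc1ccc(OC)cc1)CO | intermediate
10 | hydroxytyrosol, 2-(3,4-dihydroxyphenyl)ethanol | OCCc1ccc(O)c(O)c1 | starting material
11 | tert-butyl{2-[3,4-bis(TBSO)phenyl]ethoxy}dimethylsilane | CC(C)(C)[Si](C)(C)OCCc1ccc(O[Si](C)(C)C(C)(C)C)c(O[Si](C)(C)C(C)(C)C)c1 | intermediate
12 | 2-[3,4-bis(TBSO)phenyl]ethanol | OCCc1ccc(O[Si](C)(C)C(C)(C)C)c(O[Si](C)(C)C(C)(C)C)c1 | intermediate
13 | (triphenylphosphoranylidene)ketene | O=C=C=P(c1ccccc1)(c1ccccc1)c1ccccc1 | starting material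
14 | 2-[3,4-bis(TBSO)phenyl]ethyl (triphenylphosphoranylidene)acetate | O=C(C=P(c1ccccc1)(c1ccccc1)c1ccccc1)OCCc1ccc(O[Si](C)(C)C(C)(C)C)c(O[Si](C)(C)C(C)(C)C)c1 | intermediate
15 | (2S,3S)-3-hydroxy-2-{[(4-methoxybenzyl)oxy]methyl}butanal | C[C@H](O)[C@H](COCc1ccc(OC)cc1)C=O | intermediate (not isolated)
16 | 2-[3,4-bis(TBSO)phenyl]ethyl (2E,4S,5S)-5-hydroxy-4-{[(4-methoxybenzyl)oxy]methyl}hex-2-enoate | C[C@H](O)[C@H](COCc1ccc(OC)cc1)/C=C/C(=O)OCCc1ccc(O[Si](C)(C)C(C)(C)C)c(O[Si](C)(C)C(C)(C)C)c1 | intermediate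
17 | methyl propiolate | C#CC(=O)OC | starting material
18 | 2-[3,4-bis(TBSO)phenyl]ethyl (2E,4S,5S)-5-{[(1E)-3-methoxy-3-oxoprop-1-en-1-yl]oxy}-4-{[(4-methoxybenzyl)oxy]methyl}hex-2-enoate | COC(=O)/C=C/O[C@@H](C)[C@H](COCc1ccc(OC)cc1)/C=C/C(=O)OCCc1ccc(O[Si](C)(C)C(C)(C)C)c(O[Si](C)(C)C(C)(C)C)c1 | intermediate
19 | iodo acetoxy adduct of 18 (3-acetoxy-2-iodo-3-alkoxypropanoate, mixture at the two new centres) | COC(=O)C(I)C(OC(C)=O)O[C@@H](C)[C@H](COCc1ccc(OC)cc1)/C=C/C(=O)OCCc1ccc(O[Si](C)(C)C(C)(C)C)c(O[Si](C)(C)C(C)(C)C)c1 | intermediate (not isolated)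
20 | 2-[3,4-bis(TBSO)phenyl]ethyl (2E,4S,5S)-5-{[(1Z)-2-iodo-3-methoxy-3-oxoprop-1-en-1-yl]oxy}-4-{[(4-methoxybenzyl)oxy]methyl}hex-2-enoate | COC(=O)/C(I)=C/O[C@@H](C)[C@H](COCc1ccc(OC)cc1)/C=C/C(=O)OCCc1ccc(O[Si](C)(C)C(C)(C)C)c(O[Si](C)(C)C(C)(C)C)c1 | intermediate
21 | methyl (2S,3S,4R)-4-(2-{2-[3,4-bis(TBSO)phenyl]ethoxy}-2-oxoethyl)-3-{[(4-methoxybenzyl)oxy]methyl}-2-methyl-3,4-dihydro-2H-pyran-5-carboxylate | COC(=O)C1=CO[C@@H](C)[C@H](COCc2ccc(OC)cc2)[C@H]1CC(=O)OCCc3ccc(O[Si](C)(C)C(C)(C)C)c(O[Si](C)(C)C(C)(C)C)c3 | intermediate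
22 | methyl (2S,3S,4R)-4-(2-{2-[3,4-bis(TBSO)phenyl]ethoxy}-2-oxoethyl)-3-(hydroxymethyl)-2-methyl-3,4-dihydro-2H-pyran-5-carboxylate | COC(=O)C1=CO[C@@H](C)[C@H](CO)[C@H]1CC(=O)OCCc2ccc(O[Si](C)(C)C(C)(C)C)c(O[Si](C)(C)C(C)(C)C)c2 | intermediate
23 | methyl (2S,3R,4R)-4-(2-{2-[3,4-bis(TBSO)phenyl]ethoxy}-2-oxoethyl)-3-formyl-2-methyl-3,4-dihydro-2H-pyran-5-carboxylate | COC(=O)C1=CO[C@@H](C)[C@H](C=O)[C@H]1CC(=O)OCCc2ccc(O[Si](C)(C)C(C)(C)C)c(O[Si](C)(C)C(C)(C)C)c2 | intermediate
24 | methyl (2S,3R,4R)-4-{2-[2-(3,4-dihydroxyphenyl)ethoxy]-2-oxoethyl}-3-formyl-2-methyl-3,4-dihydro-2H-pyran-5-carboxylate | COC(=O)C1=CO[C@@H](C)[C@H](C=O)[C@H]1CC(=O)OCCc1ccc(O)c(O)c1 | target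

**Step count**
Total: 14 steps. Longest linear sequence: 11 steps (steps 1–4 and 8–14, from 1); nine steps from the chiral-pool ester 6.

**Steps most likely to fail**

Step 11. The vinyl radical may be reduced by the silane before it closes, may shift a hydrogen atom from C3–H, or may add to C4 with too little facial bias. The fallback makes the same C4–C5 bond by a two-electron route, a reductive Heck cyclisation of 20 with Pd(OAc)2, PPh3 and HCO2Na in DMF at 70 °C. Zerovalent palladium inserts into the C–I bond, the vinylpalladium species adds syn across the enoate in the 6-exo mode, and formate reduces the resulting palladium enolate. The fallback sets out from 20 and returns to the route at 21; it creates no new compound (entry F0).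

Step 10. Electrophilic iodine may attack the electron-rich silylated catechol ring, the acid may cleave the enol ether, or the elimination may stall at the adduct. The fallback introduces iodine before the catechol fragment is present. Setting out from 8, oxa-Michael addition to 17 (N-methylmorpholine, CH2Cl2) would give methyl (2S,3S)-3-{[(1E)-3-methoxy-3-oxoprop-1-en-1-yl]oxy}-2-{[(4-methoxybenzyl)oxy]methyl}butanoate F1. NIS/AcOH would convert it into the iodo acetoxy adduct of F1 F2, and Et3N would then give methyl (2S,3S)-3-{[(1Z)-2-iodo-3-methoxy-3-oxoprop-1-en-1-yl]oxy}-2-{[(4-methoxybenzyl)oxy]methyl}butanoate F3. iBu2AlH in CH2Cl2 at −78 °C should reduce the saturated ester, the more electrophilic of the two because the vinylogous carbonate ester is deactivated by the enol-ether oxygen, to methyl (2Z)-2-iodo-3-{[(2S,3S)-3-formyl-4-[(4-methoxybenzyl)oxy]butan-2-yl]oxy}acrylate F4. Wittig olefination of this aldehyde with 14 returns to the route at 20.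

Step 12. The freed primary alcohol may lactonise onto the neighbouring side-chain ester and expel the protected hydroxytyrosol. The fallback exchanges the PMB group for a silyl ether before ring closure, where the (E)-enoate geometry rules out lactonisation, and later oxidises the silyl ether directly. Setting out from 20, DDQ would give 2-[3,4-bis(TBSO)phenyl]ethyl (2E,4S,5S)-4-(hydroxymethyl)-5-{[(1Z)-2-iodo-3-methoxy-3-oxoprop-1-en-1-yl]oxy}hex-2-enoate F5. TESCl/imidazole would give its triethylsilyl ether, 2-[3,4-bis(TBSO)phenyl]ethyl (2E,4S,5S)-5-{[(1Z)-2-iodo-3-methoxy-3-oxoprop-1-en-1-yl]oxy}-4-{[(triethylsilyl)oxy]methyl}hex-2-enoate F6. The radical conditions of step 11 would close it to methyl (2S,3S,4R)-4-(2-{2-[3,4-bis(TBSO)phenyl]ethoxy}-2-oxoethyl)-2-methyl-3-{[(triethylsilyl)oxy]methyl}-3,4-dihydro-2H-pyran-5-carboxylate F7. Swern conditions ((COCl)2, DMSO, CH2Cl2, −78 °C; then Et3N), which are known to turn primary triethylsilyl ethers straight into aldehydes without a free alcohol, would then deliver 23, where the route is rejoined.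

**Further compounds**
F0 | step 11 | none | none
F1 | step 10 | methyl (2S,3S)-3-{[(1E)-3-methoxy-3-oxoprop-1-en-1-yl]oxy}-2-{[(4-methoxybenzyl)oxy]methyl}butanoate | COC(=O)/C=C/O[C@@H](C)[C@H](COCc1ccc(OC)cc1)C(=O)OC
F2 | step 10 | iodo acetoxy adduct of F1 (mixture at the two new centres) | COC(=O)C(I)C(OC(C)=O)O[C@@H](C)[C@H](COCc1ccc(OC)cc1)C(=O)OC
F3 | step 10 | methyl (2S,3S)-3-{[(1Z)-2-iodo-3-methoxy-3-oxoprop-1-en-1-yl]oxy}-2-{[(4-methoxybenzyl)oxy]methyl}butanoate | COC(=O)/C(I)=C/O[C@@H](C)[C@H](COCc1ccc(OC)cc1)C(=O)OC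
F4 | step 10 | methyl (2Z)-2-iodo-3-{[(2S,3S)-3-formyl-4-[(4-methoxybenzyl)oxy]butan-2-yl]oxy}acrylate | COC(=O)/C(I)=C/O[C@@H](C)[C@H](COCc1ccc(OC)cc1)C=O
F5 | step 12 | 2-[3,4-bis(TBSO)phenyl]ethyl (2E,4S,5S)-4-(hydroxymethyl)-5-{[(1Z)-2-iodo-3-methoxy-3-oxoprop-1-en-1-yl]oxy}hex-2-enoate | COC(=O)/C(I)=C/O[C@@H](C)[C@H](CO)/C=C/C(=O)OCCc1ccc(O[Si](C)(C)C(C)(C)C)c(O[Si](C)(C)C(C)(C)C)c1
F6 | step 12 | 2-[3,4-bis(TBSO)phenyl]ethyl (2E,4S,5S)-5-{[(1Z)-2-iodo-3-methoxy-3-oxoprop-1-en-1-yl]oxy}-4-{[(triethylsilyl)oxy]methyl}hex-2-enoate | COC(=O)/C(I)=C/O[C@@H](C)[C@H](CO[Si](CC)(CC)CC)/C=C/C(=O)OCCc1ccc(O[Si](C)(C)C(C)(C)C)c(O[Si](C)(C)C(C)(C)C)c1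
F7 | step 12 | methyl (2S,3S,4R)-4-(2-{2-[3,4-bis(TBSO)phenyl]ethoxy}-2-oxoethyl)-2-methyl-3-{[(triethylsilyl)oxy]methyl}-3,4-dihydro-2H-pyran-5-carboxylate | COC(=O)C1=CO[C@@H](C)[C@H](CO[Si](CC)(CC)CC)[C@H]1CC(=O)OCCc2ccc(O[Si](C)(C)C(C)(C)C)c(O[Si](C)(C)C(C)(C)C)c2
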